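**Fixed ratio.** If both substrates are consumed at rates carrying the same reagent and catalyst factors, those factors cancel when one rate is divided by the other. Integrated, the logarithm of the left-handed substrate's remaining fraction stays a constant multiple of the right-handed one's, however the reagent and catalyst vary.

| flask | left-handed substrate | right-handed substrate | reagent | catalyst | remark | time |
|---|---|---|---|---|---|---|
| theta | 10 mM | 10 mM | 12 mM | 20 µM | the very flask that is asked about, followed so far |  |
| eta | 10 mM | 10 mM | 8 mM | 20 µM | run made earlier |  |
| flask | 10 mM | 10 mM | 12.0 mM | 20 µM |  | 1.5 h |

| run | time / min | right-handed substrate / % | left-handed substrate / % | left-handed product / % |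
|---|---|---|---|---|
| theta | 10.0 | 43.3 | 39.4 | 10.4 |
| theta | 20.0 | 40.8 | 35.7 | 14.3 |
| theta | 25.0 | 40.7 | 34.2 | 15.5 |
| theta | 40.0 | 38.7 | 32.7 | 16.9 |
| theta | 50.0 | 38.4 | 31.4 | 18.5 |
| eta | 20.0 | 42.9 | 38.9 | 11.1 |
| eta | 40.0 | 41.4 | 36.4 | 13.9 |
| eta | 50.0 | 40.8 | 35.3 | 14.0 |
| eta | 80.0 | 39.8 | 34.9 | 15.0 |
| eta | 90.0 | 40.5 | 34.4 | 15.6 |

(standard deviation of a reading: 0.3 percentage points)

- catalyst is single-handed; left-handed substrate and right-handed substrate are mirror images of each other, charged as a racemate, each of them at the stated concentration

- whether the excess of right-handed substrate over left-handed substrate among what is left of the two reaches 95% by 1.5 h (no / yes)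
- the highest excess of right-handed substrate over left-handed substrate among what is left of the two up to 1.5 h

**Reading it.** Each substrate starts at half the percentage scale. Theta's last reading gives this multiple, the selectivity factor, as 1.76, and eta's gives 1.77.

**Reagent.** By hand, an excess of 95% requires the left-handed substrate to fall to 0.0210% of its charge. At one reagent per substrate, that costs 19.9 mM, more than the 12.0 mM charged. The runs agree in direction: at its last reading eta, with 8 mM, reads an excess of 8.14%, while theta, with 12 mM, reads a higher 10.0% at its own last reading.

**Catalyst.** By hand, it cancels from the factor and changes the pace along the same curve. Both runs hold it at 20 µM, so neither tests this.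

**Time.** Theta's left-handed substrate drops 3.7 percentage points from 10.0 min to 20.0 min, then 2.8 points from 25.0 min to 50.0 min. As my own estimate, I allow the same drop again for one more doubling of the time, which reaches past 1.5 h. The factor then gives 12.0%, so I answer no and commit to a top between 10.0% and 12.0%.

**Forecast.** The forecast reads a selectivity of about 1.7, “steady in both runs”, and gives no with a top of 11%.

**Result.** The flask answers no, with a top of 10.1%.

    reagent + catalyst + left-handed substrate → catalyst + left-handed product (k = 2950 L² mol⁻² s⁻¹)
    reagent + catalyst + right-handed substrate → catalyst + right-handed product (k = 1720 L² mol⁻² s⁻¹)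
    2 reagent → homo dimer (k = 0.0729 L mol⁻¹ s⁻¹)

**End state.** At 1.50 h, the flask keeps 0.80% of its reagent, the limiting reagent, and 62% of its left-handed substrate. The factor turns that 62% into 76.2% of the right-handed substrate's charge, against 75% in the flask. The neighbour charged with 48 mM of reagent keeps 35% of its left-handed substrate, for which the factor gives an excess of 22.3%; that neighbour's top is 21.5%.

The earlier runs and the new flask are calculated with made-up constants; the scatter is artificial.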